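1. Late in both earlier runs Z slows: from 2.00 min to 3.00 min, Sunday's run moves from 43.3 % to 46.6 % and Wednesday's from 37.8 % to 39.7 %. The level where Z flattens is therefore the thing to watch.

in all of them: temperature 30 °C

|  | D | J | remark | time |
|---|---|---|---|---|
| Sunday's | 0.088 M | 1.5 µM | run made earlier |  |
| Wednesday's | 0.12 M | 1.5 µM | run made earlier |  |
| winter | 0.059 M | 3.0 µM |  | 8.0 min |
| dawn | 0.059 M | 2.5 µM |  | 8.0 min |
| spring | 0.059 M | 1.5 µM |  | 8.0 min |
| summer | 0.059 M | 5.0 µM |  | 8.0 min |
| dusk | 0.059 M | 0.80 µM |  | 8.0 min |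

| run | time / min | Z / % |
|---|---|---|
| Sunday's | 0.167 | 13.2 |
| Sunday's | 0.417 | 21.5 |
| Sunday's | 0.833 | 31.3 |
| Sunday's | 1.33 | 37.6 |
| Sunday's | 1.50 | 38.5 |
| Sunday's | 2.00 | 43.3 |
| Sunday's | 3.00 | 46.6 |
| Wednesday's | 0.167 | 11.2 |
| Wednesday's | 0.417 | 19.2 |
| Wednesday's | 0.833 | 25.9 |
| Wednesday's | 1.33 | 33.3 |
| Wednesday's | 1.50 | 34.9 |
| Wednesday's | 2.00 | 37.8 |
| Wednesday's | 3.00 | 39.7 |

(readings scatter by 1 percentage point)

- the numbers in the tables scatter by 1 percentage point (one standard deviation)
- what may be going on: D -> G; D + J -> Z + J; J -> X; J -> L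
- no earlier run changes the charge of J; that part of a forecast is a guess

1. the flasks by amount of Z, in percent of the D charged, highest first, at 8.0 min (winter / dawn / spring / summer / dusk)
2. the amount of Z, in percent of the D charged of the flask you put first, at 8.0 min
3. the amount of Z, in percent of the D charged of the flask you put last, at 8.0 min

2. The bench rule says that a charge of J makes a fixed amount of Z before it stops. Last-reading cZ per cJ charged (the total turnover number) reads 27300 on Sunday's run and 31800 on Wednesday's. Their mean is the turnover capacity N, 29500, a rough reading.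

3. The capacity ratio r = N·cJ/cD sets J's capacity against the charge of D. The even case, r = 1, is the zero of the scale and the border of the rule. For the new flasks, with cD at 0.059 M, it falls at cJ = 2.00 µM.

4. Dusk lies below the border: its capacity of 23.6 mM is smaller than cD, so my reckoning for dusk's Z is r = 40.1 %. Summer lies above it, with r = 2.50, so the rule asks for more Z than the charge holds and stops working. If the rate follows the falling cD, my reckoning for summer's Z is 1 − exp(−r), which gives 91.8 %. With cD equal, my order follows cJ: summer, winter, dawn, spring, dusk.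

5. The forecast gives summer > winter > dawn > spring > dusk, with 78 % and 43 %: “Any unseen enzyme death would lower these”.

6. The flasks give summer > winter > dawn > spring > dusk, with 85.9 % for summer and 42.5 % for dusk.

    D → G (k = 7.51 × 10⁻⁴ s⁻¹, Ea = 85.0 kJ mol⁻¹)
    D + J → Z + J, rate k2*[D]*[J]/(1 + ([D]/Km2) + ([Z]/Kp2)) (0.110 M, 8.82 mM, k = 20900 L mol⁻¹ s⁻¹, Ea = 34.0 kJ mol⁻¹)
    J → X (k = 0.00929 s⁻¹, Ea = 95.0 kJ mol⁻¹)
    J → L (k = 3.63 × 10⁻⁵ s⁻¹, Ea = 253 kJ mol⁻¹)
    (constants at 30 °C)

Dusk ends near its r of 40.1 %, and the plateau holds: ten times as long leaves 42.7 %. At 8.00 min dusk still holds D at 38.5 %, while J stands at 1.14 %. In dusk the loss of J to X is the largest single effect, acting together with the crowding by Z. Dusk without the loss reaches 74.9 %, and without the crowding 71.0 %.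

7. Dusk read at 2.0 min has J at 32.7 %, so N times the J lost gives 27.0 %. Z in that flask stands at 35.1 %, more than the reckoning.

The data stem from a simulated flask for substances that don't exist.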